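**Plan**

- Retrosynthesis first removes the acetate and the four phenol protecting groups, then cuts C7'–C8' and C9'–C10' on either side of the cis alkene.
- Enabling feature: C8' and C9' each carry one hydrogen and one unbranched (CH2)7 arm ending in ring A or ring B, so C8'=C9' is acetylene that has taken up two alkyl groups on the same face.
- Both arms come from 5-bromoresorcinol and hept-6-yn-1-ol (Sonogashira coupling, hydrogenation, iodination); ring B is carried as a bis(silyl ether), ring A as a silyl ether plus a 4-methoxybenzyl ether.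
- Forward: the ring B iodide becomes an alkyllithium, then a cuprate, which adds syn to acetylene and is alkylated by the ring A iodide in the same flask; no ring is formed.
- There is no stereocentre; the Z geometry comes from the syn carbocupration and the retentive alkylation. The endgame is 4-methoxybenzyl removal, acetylation and desilylation.

Key step: step 10

Remark: ring A is the acetoxy-bearing ring, ring B the 3,5-dihydroxyphenyl ring, and the chain is numbered C1' (on ring A) to C16' (on ring B); TBS = tert-butyldimethylsilyl, PMB = 4-methoxybenzyl.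

**Route**

Step 1
Reactants: 1 5-bromobenzene-1,3-diol
Product: 2 1-bromo-3,5-bis(tert-butyldimethylsilyloxy)benzene
Conditions: TBSCl (2.4 equiv), imidazole (5 equiv), DMF, 0 °C → rt
Reagents that add atoms: tert-butyldimethylsilyl chloride (TBSCl), CC(C)(C)[Si](C)(C)Cl
Why: Imidazole-promoted O-silylation of both phenols is standard and gives aryl silyl ethers that tolerate amines, hydrogenation, iodination and low-temperature organometallics.

Step 2
Reactants: 2 1-bromo-3,5-bis(tert-butyldimethylsilyloxy)benzene; 3 hept-6-yn-1-ol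
Product: 4 7-[3,5-bis(tert-butyldimethylsilyloxy)phenyl]hept-6-yn-1-ol
Conditions: Pd(PPh3)2Cl2 (5 mol %), CuI (10 mol %), Et3N–DMF, degassed, 70 °C
Reagents that add atoms: none
Why: Sonogashira coupling of an aryl bromide with a terminal alkyne tolerates the free primary alcohol and the aryl silyl ethers and installs the full seven-carbon arm in one operation.

Step 3
Reactants: 4 7-[3,5-bis(tert-butyldimethylsilyloxy)phenyl]hept-6-yn-1-ol
Product: 5 7-[3,5-bis(tert-butyldimethylsilyloxy)phenyl]heptan-1-ol
Conditions: H2 (1 atm), 10% Pd/C, EtOAc, rt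
Reagents that add atoms: none
Why: Catalytic hydrogenation over Pd/C saturates the aryl alkyne completely, and nothing else in the molecule is reducible in EtOAc.

Step 4
Reactants: 5 7-[3,5-bis(tert-butyldimethylsilyloxy)phenyl]heptan-1-ol
Product: 6 1-(7-iodoheptyl)-3,5-bis(tert-butyldimethylsilyloxy)benzene
Conditions: I2, PPh3, imidazole, CH2Cl2, 0 °C → rt
Reagents that add atoms: iodine, II
Why: Appel-type iodination converts the primary alcohol into the iodide through an alkoxyphosphonium ion under near-neutral conditions that leave aryl silyl ethers intact.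

Step 5
Reactants: 1 5-bromobenzene-1,3-diol
Product: 7 3-bromo-5-(4-methoxybenzyloxy)phenol
Conditions: 1 (2 equiv), PMBCl (1 equiv), K2CO3 (1.1 equiv), DMF, rt
Reagents that add atoms: 4-methoxybenzyl chloride (PMBCl), COc1ccc(CCl)cc1
Why: Williamson etherification of the symmetric diphenol, run with the diol in excess, should favour the monoether statistically, and the diether and recovered 1 are removed by chromatography.

Step 6
Reactants: 7 3-bromo-5-(4-methoxybenzyloxy)phenol
Product: 8 [3-bromo-5-(4-methoxybenzyloxy)phenoxy](tert-butyl)dimethylsilane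
Conditions: TBSCl (1.2 equiv), imidazole (2.5 equiv), DMF, rt
Reagents that add atoms: tert-butyldimethylsilyl chloride (TBSCl), CC(C)(C)[Si](C)(C)Cl
Why: Imidazole-promoted O-silylation caps the remaining phenol, so the two ring A oxygens now carry orthogonal groups (oxidatively labile PMB, fluoride-labile TBS).

Step 7
Reactants: 8 [3-bromo-5-(4-methoxybenzyloxy)phenoxy](tert-butyl)dimethylsilane; 3 hept-6-yn-1-ol
Product: 9 7-[3-(tert-butyldimethylsilyloxy)-5-(4-methoxybenzyloxy)phenyl]hept-6-yn-1-ol
Conditions: Pd(PPh3)2Cl2 (5 mol %), CuI (10 mol %), Et3N–DMF, degassed, 70 °C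
Reagents that add atoms: none
Why: The same Sonogashira coupling as in step 2 applies, since the benzyl and silyl ethers are inert to zerovalent palladium and triethylamine.

Step 8
Reactants: 9 7-[3-(tert-butyldimethylsilyloxy)-5-(4-methoxybenzyloxy)phenyl]hept-6-yn-1-ol
Product: 10 7-[3-(tert-butyldimethylsilyloxy)-5-(4-methoxybenzyloxy)phenyl]heptan-1-ol
Conditions: H2 (1 atm), 5% Pd/C, pyridine (0.5 equiv), EtOAc, rt
Reagents that add atoms: none
Why: Chemoselective heterogeneous hydrogenation saturates the alkyne, while pyridine as a catalyst poison is known to suppress hydrogenolysis of phenolic 4-methoxybenzyl ethers on Pd/C and EtOAc avoids the silyl ether loss seen in methanol.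

Step 9
Reactants: 10 7-[3-(tert-butyldimethylsilyloxy)-5-(4-methoxybenzyloxy)phenyl]heptan-1-ol
Product: 11 tert-butyl[3-(7-iodoheptyl)-5-(4-methoxybenzyloxy)phenoxy]dimethylsilane
Conditions: I2, PPh3, imidazole, CH2Cl2, 0 °C → rt
Reagents that add atoms: iodine, II
Why: Appel-type iodination of the primary alcohol proceeds as in step 4 and affects neither the PMB nor the silyl ether.

Step 10
Reactants: 6 1-(7-iodoheptyl)-3,5-bis(tert-butyldimethylsilyloxy)benzene; 12 acetylene; 11 tert-butyl[3-(7-iodoheptyl)-5-(4-methoxybenzyloxy)phenoxy]dimethylsilane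
Product: 16 tert-butyl{3-[(8Z)-16-[3,5-bis(tert-butyldimethylsilyloxy)phenyl]hexadec-8-en-1-yl]-5-(4-methoxybenzyloxy)phenoxy}dimethylsilane, via ring B heptyllithium 13 (not isolated), via lithium dialkylcuprate 14 (not isolated), via lithium di-(Z)-alkenylcuprate 15 (not isolated)
Conditions: 6 (2.0 equiv), t-BuLi (4.0 equiv), Et2O–pentane, −78 °C; CuBr·SMe2 (1.0 equiv), Et2O, −45 °C; HC≡CH (2.0 equiv, gas burette), −50 → −25 °C; then THF, HMPA, P(OEt)3, 11 (1.7 equiv), −40 °C → rt
Reagents that add atoms: none
Why: Iodine–lithium exchange with two equivalents of t-BuLi turns 6 into the primary alkyllithium 13, two equivalents of which combine with CuBr·SMe2 to the lithium dialkylcuprate 14, and 14 delivers both alkyl groups to two molecules of acetylene through a four-centre syn transition state to give the di-(Z)-alkenylcuprate 15. The primary iodide 11 then adds oxidatively to monovalent copper and the trivalent copper intermediate eliminates reductively with retention at the alkenyl carbon, so that C7'–C8' and C9'–C10' are both made and the two heptyl arms end up cis. The closest known reaction type is the Normant carbocupration of acetylene by lithium dialkylcuprates followed by alkylation of the Z-alkenylcuprate with a primary alkyl iodide in the presence of HMPA and P(OEt)3, as practised for Z-alkene pheromones. No ring is closed and no stereocentre is created; the only stereochemical element, the Z geometry of C8'=C9', is fixed by the syn addition and by the configurational stability of the alkenyl–copper bond below −25 °C. The step needs one acetylene insertion per copper–carbon bond and no attack on the ethers: acetylene is symmetric so no regiochemistry arises, metered acetylene and temperatures below −25 °C should prevent a second insertion, the exchange at −78 °C is much faster than attack of an organolithium on silicon, and the primary C–I bond of 11 is the only electrophilic site offered to 15, with 11 kept as the limiting component.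

Step 11
Reactants: 16 tert-butyl{3-[(8Z)-16-[3,5-bis(tert-butyldimethylsilyloxy)phenyl]hexadec-8-en-1-yl]-5-(4-methoxybenzyloxy)phenoxy}dimethylsilane
Product: 17 3-[(8Z)-16-[3,5-bis(tert-butyldimethylsilyloxy)phenyl]hexadec-8-en-1-yl]-5-(tert-butyldimethylsilyloxy)phenol
Conditions: DDQ (1.3 equiv), CH2Cl2–pH 7 phosphate buffer (10:1), 0 °C → rt
Reagents that add atoms: none
Why: Oxidative PMB cleavage by DDQ (hydride abstraction to the 4-methoxybenzyl oxocarbenium ion, then hydrolysis) should free only the ring A phenol, because silyl ethers, the isolated Z-alkene and benzylic positions meta to oxygen are not oxidised under buffered conditions.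

Step 12
Reactants: 17 3-[(8Z)-16-[3,5-bis(tert-butyldimethylsilyloxy)phenyl]hexadec-8-en-1-yl]-5-(tert-butyldimethylsilyloxy)phenol
Product: 18 3-[(8Z)-16-[3,5-bis(tert-butyldimethylsilyloxy)phenyl]hexadec-8-en-1-yl]-5-(tert-butyldimethylsilyloxy)phenyl acetate
Conditions: Ac2O, pyridine, DMAP (cat.), CH2Cl2, 0 °C → rt
Reagents that add atoms: acetic anhydride, CC(=O)OC(C)=O
Why: DMAP-catalysed O-acylation of the single free phenol places the acetate on the correct ring A oxygen, since the other three phenols are still silylated.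

Step 13
Reactants: 18 3-[(8Z)-16-[3,5-bis(tert-butyldimethylsilyloxy)phenyl]hexadec-8-en-1-yl]-5-(tert-butyldimethylsilyloxy)phenyl acetate
Product: 19 Oncostemonol B, 3-[(8Z)-16-(3,5-dihydroxyphenyl)hexadec-8-en-1-yl]-5-hydroxyphenyl acetate
Conditions: HF·pyridine, pyridine, THF, 0 °C → rt
Reagents that add atoms: none
Why: Fluoride-mediated desilylation under mildly acidic conditions removes the three aryl silyl groups as the silyl fluoride and releases neutral phenols, so the aryl acetate should neither hydrolyse nor transfer as it could with basic fluoride, and the Z-alkene is untouched.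

**Compound list**

1 | 5-bromobenzene-1,3-diol | Oc1cc(O)cc(Br)c1 | starting material
2 | 1-bromo-3,5-bis(tert-butyldimethylsilyloxy)benzene | Brc1cc(O[Si](C)(C)C(C)(C)C)cc(O[Si](C)(C)C(C)(C)C)c1 | intermediate
3 | hept-6-yn-1-ol | OCCCCCC#C | starting material
4 | 7-[3,5-bis(tert-butyldimethylsilyloxy)phenyl]hept-6-yn-1-ol | OCCCCCC#Cc1cc(O[Si](C)(C)C(C)(C)C)cc(O[Si](C)(C)C(C)(C)C)c1 | intermediate
5 | 7-[3,5-bis(tert-butyldimethylsilyloxy)phenyl]heptan-1-ol | OCCCCCCCc1cc(O[Si](C)(C)C(C)(C)C)cc(O[Si](C)(C)C(C)(C)C)c1 | intermediate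
6 | 1-(7-iodoheptyl)-3,5-bis(tert-butyldimethylsilyloxy)benzene | ICCCCCCCc1cc(O[Si](C)(C)C(C)(C)C)cc(O[Si](C)(C)C(C)(C)C)c1 | intermediate
7 | 3-bromo-5-(4-methoxybenzyloxy)phenol | COc1ccc(COc2cc(O)cc(Br)c2)cc1 | intermediate
8 | [3-bromo-5-(4-methoxybenzyloxy)phenoxy](tert-butyl)dimethylsilane | COc1ccc(COc2cc(Br)cc(O[Si](C)(C)C(C)(C)C)c2)cc1 | intermediate
9 | 7-[3-(tert-butyldimethylsilyloxy)-5-(4-methoxybenzyloxy)phenyl]hept-6-yn-1-ol | COc1ccc(COc2cc(C#CCCCCCO)cc(O[Si](C)(C)C(C)(C)C)c2)cc1 | intermediate
10 | 7-[3-(tert-butyldimethylsilyloxy)-5-(4-methoxybenzyloxy)phenyl]heptan-1-ol | COc1ccc(COc2cc(CCCCCCCO)cc(O[Si](C)(C)C(C)(C)C)c2)cc1 | intermediate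
11 | tert-butyl[3-(7-iodoheptyl)-5-(4-methoxybenzyloxy)phenoxy]dimethylsilane | COc1ccc(COc2cc(CCCCCCCI)cc(O[Si](C)(C)C(C)(C)C)c2)cc1 | intermediate
12 | acetylene | C#C | starting material
13 | 7-[3,5-bis(tert-butyldimethylsilyloxy)phenyl]heptyllithium | [Li]CCCCCCCc1cc(O[Si](C)(C)C(C)(C)C)cc(O[Si](C)(C)C(C)(C)C)c1 | intermediate
14 | lithium bis{7-[3,5-bis(tert-butyldimethylsilyloxy)phenyl]heptyl}cuprate | [Li+].[Cu-](CCCCCCCc1cc(O[Si](C)(C)C(C)(C)C)cc(O[Si](C)(C)C(C)(C)C)c1)CCCCCCCc1cc(O[Si](C)(C)C(C)(C)C)cc(O[Si](C)(C)C(C)(C)C)c1 | intermediate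
15 | lithium bis{(1Z)-9-[3,5-bis(tert-butyldimethylsilyloxy)phenyl]non-1-en-1-yl}cuprate | [Li+].[Cu-](/C=C\CCCCCCCc1cc(O[Si](C)(C)C(C)(C)C)cc(O[Si](C)(C)C(C)(C)C)c1)/C=C\CCCCCCCc1cc(O[Si](C)(C)C(C)(C)C)cc(O[Si](C)(C)C(C)(C)C)c1 | intermediate
16 | tert-butyl{3-[(8Z)-16-[3,5-bis(tert-butyldimethylsilyloxy)phenyl]hexadec-8-en-1-yl]-5-(4-methoxybenzyloxy)phenoxy}dimethylsilane | COc1ccc(COc2cc(CCCCCCC/C=C\CCCCCCCc3cc(O[Si](C)(C)C(C)(C)C)cc(O[Si](C)(C)C(C)(C)C)c3)cc(O[Si](C)(C)C(C)(C)C)c2)cc1 | intermediate
17 | 3-[(8Z)-16-[3,5-bis(tert-butyldimethylsilyloxy)phenyl]hexadec-8-en-1-yl]-5-(tert-butyldimethylsilyloxy)phenol | Oc1cc(CCCCCCC/C=C\CCCCCCCc2cc(O[Si](C)(C)C(C)(C)C)cc(O[Si](C)(C)C(C)(C)C)c2)cc(O[Si](C)(C)C(C)(C)C)c1 | intermediate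
18 | 3-[(8Z)-16-[3,5-bis(tert-butyldimethylsilyloxy)phenyl]hexadec-8-en-1-yl]-5-(tert-butyldimethylsilyloxy)phenyl acetate | CC(=O)Oc1cc(CCCCCCC/C=C\CCCCCCCc2cc(O[Si](C)(C)C(C)(C)C)cc(O[Si](C)(C)C(C)(C)C)c2)cc(O[Si](C)(C)C(C)(C)C)c1 | intermediate
19 | Oncostemonol B, 3-[(8Z)-16-(3,5-dihydroxyphenyl)hexadec-8-en-1-yl]-5-hydroxyphenyl acetate | CC(=O)Oc1cc(O)cc(CCCCCCC/C=C\CCCCCCCc2cc(O)cc(O)c2)c1 | target

**Step count**

Total: 13 steps. Longest linear sequence: 9 steps (steps 5–13, from 1).

**Steps most likely to fail, with fallbacks**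

Step 10. The risks are attack of the organolithium on an aryl silyl ether during or after the exchange, a second acetylene insertion if the temperature or the gas dosing drifts, and sluggish alkylation of the alkenylcuprate by the elaborate primary iodide with erosion of geometry on warming. The fallback keeps acetylene-derived C8'/C9' but joins the arms by acetylide alkylation and sets the geometry by semi-hydrogenation; it sets out from 6 and rejoins the route at 16. Iodide 6 is alkylated with commercial lithium (trimethylsilyl)acetylide in THF–DMPU (−78 °C → rt) to give {9-[3,5-bis(tert-butyldimethylsilyloxy)phenyl]non-1-yn-1-yl}trimethylsilane F1. Catalytic AgNO3 in acetone–water removes the alkynyl silyl group selectively and leaves the aryl silyl ethers, giving 1-(non-8-yn-1-yl)-3,5-bis(tert-butyldimethylsilyloxy)benzene F2. Deprotonation with n-BuLi in THF at −78 °C gives the lithium alkynide of F2 F3, which is alkylated in the same flask by iodide 11 (DMPU, −78 °C → rt) to the internal alkyne tert-butyl{3-[16-[3,5-bis(tert-butyldimethylsilyloxy)phenyl]hexadec-8-yn-1-yl]-5-(4-methoxybenzyloxy)phenoxy}dimethylsilane F4. Semi-hydrogenation over Pd/CaCO3 poisoned with Pb(OAc)2 and quinoline (H2, EtOAc), which does not hydrogenolyse benzyl ethers, should then deliver the Z-alkene 16 by syn addition of hydrogen.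

Step 8. The risks are partial hydrogenolysis of the phenolic PMB ether before the alkyne is fully saturated, or silyl loss on the catalyst surface. The fallback avoids any hydrogenation of the PMB-bearing arm by attaching a saturated chain directly; it sets out from 8 and rejoins the route at 11. Commercial 7-bromohept-1-ene is hydroborated with 9-BBN-H in THF to 9-(7-bromoheptyl)-9-borabicyclo[3.3.1]nonane F5. F5 is coupled in the same flask with bromide 8 (Pd(dppf)Cl2, K3PO4, THF–H2O, 40–50 °C; B-alkyl Suzuki–Miyaura coupling) to give [3-(7-bromoheptyl)-5-(4-methoxybenzyloxy)phenoxy](tert-butyl)dimethylsilane F6. Finkelstein exchange (NaI, acetone, reflux) converts F6 into iodide 11, so steps 7–9 are bypassed.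

Step 11. The risks are slow hydride abstraction from an aryl (as opposed to alkyl) PMB ether and oxidative degradation of the electron-rich silyloxyarenes or of the liberated phenol by DDQ. The fallback removes the need for any orthogonal group by using the symmetry of the fully deprotected tetraphenol; it sets out from 6 and rejoins the route at the target 19. The cuprate sequence of step 10 (through 13, 14 and 15) is run with 6 as the alkylating iodide as well, giving the C2-symmetric tetrakis(silyl ether) (8Z)-1,16-bis[3,5-bis(tert-butyldimethylsilyloxy)phenyl]hexadec-8-ene F7. Bu4NF in THF removes all four silyl groups to give 5,5'-[(8Z)-hexadec-8-ene-1,16-diyl]di(benzene-1,3-diol) F8, whose four hydroxyl groups are equivalent by symmetry. Acetylation with one equivalent of Ac2O (pyridine, CH2Cl2, −20 °C) can therefore give only one monoacetate, 19. It is separated from unreacted F8 and over-acetylated material, both of which can be returned to F8 by methanolysis (K2CO3, MeOH) and recycled.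

**Further compounds**

F1 | step 10 | {9-[3,5-bis(tert-butyldimethylsilyloxy)phenyl]non-1-yn-1-yl}trimethylsilane | C[Si](C)(C)C#CCCCCCCCc1cc(O[Si](C)(C)C(C)(C)C)cc(O[Si](C)(C)C(C)(C)C)c1
F2 | step 10 | 1-(non-8-yn-1-yl)-3,5-bis(tert-butyldimethylsilyloxy)benzene | C#CCCCCCCCc1cc(O[Si](C)(C)C(C)(C)C)cc(O[Si](C)(C)C(C)(C)C)c1
F3 | step 10 | lithium alkynide of F2, {9-[3,5-bis(tert-butyldimethylsilyloxy)phenyl]non-1-yn-1-yl}lithium | [Li]C#CCCCCCCCc1cc(O[Si](C)(C)C(C)(C)C)cc(O[Si](C)(C)C(C)(C)C)c1
F4 | step 10 | tert-butyl{3-[16-[3,5-bis(tert-butyldimethylsilyloxy)phenyl]hexadec-8-yn-1-yl]-5-(4-methoxybenzyloxy)phenoxy}dimethylsilane | COc1ccc(COc2cc(CCCCCCCC#CCCCCCCCc3cc(O[Si](C)(C)C(C)(C)C)cc(O[Si](C)(C)C(C)(C)C)c3)cc(O[Si](C)(C)C(C)(C)C)c2)cc1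
F5 | step 8 | 9-(7-bromoheptyl)-9-borabicyclo[3.3.1]nonane | BrCCCCCCCB1C2CCCC1CCC2
F6 | step 8 | [3-(7-bromoheptyl)-5-(4-methoxybenzyloxy)phenoxy](tert-butyl)dimethylsilane | COc1ccc(COc2cc(CCCCCCCBr)cc(O[Si](C)(C)C(C)(C)C)c2)cc1
F7 | step 11 | (8Z)-1,16-bis[3,5-bis(tert-butyldimethylsilyloxy)phenyl]hexadec-8-ene | CC(C)(C)[Si](C)(C)Oc1cc(CCCCCCC/C=C\CCCCCCCc2cc(O[Si](C)(C)C(C)(C)C)cc(O[Si](C)(C)C(C)(C)C)c2)cc(O[Si](C)(C)C(C)(C)C)c1
F8 | step 11 | 5,5'-[(8Z)-hexadec-8-ene-1,16-diyl]di(benzene-1,3-diol) | Oc1cc(O)cc(CCCCCCC/C=C\CCCCCCCc2cc(O)cc(O)c2)c1
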